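A closed, stirred vessel holds a solid substrate that passes into solution; what dissolves meets partner, giving target, or meets target, giving side product.

solid substrate 0.050 M; partner 2.00 equiv; time 80 s

    dissolved substrate + target → side product (k1 = 32 M⁻¹ s⁻¹)
    solid substrate ⇌ dissolved substrate, rate k2*(cs2 - [dissolved substrate]) while solid is left; crystals form when [dissolved substrate] > cs2 (cs2 = 33 mM, k2 = 0.010 s⁻¹)
    dissolved substrate + partner → target (k3 = 16 M⁻¹ s⁻¹)
    partner → decomposed reagent (k4 = 0.010 s⁻¹)
    solid substrate → decomposition product (k5 = 5.1 × 10⁻⁵ s⁻¹)

1. how much target there is at 80 s, in percent of the solid substrate charged
2. concentration of dissolved substrate in solution at 80 s, in percent of saturation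

- percentages count the solid substrate that a species holds: one side product counts as two
- solid, in amounts per volume of the solution: solid substrate
- at the start none of the solid substrate is in solution
- dissolved substrate means what is dissolved; the solid is not counted in it
- run time (flask): 80 s

Examiner: How much dissolved substrate do you expect?

Candidate: A low level. With the partner as charged, the half-life of dissolved substrate by reaction with partner alone is 0.43 s, short against the 69 s in which the partner halves by its own decay, so the dissolved substrate can follow its surroundings, and what arrives leaves again: a quasi-steady state.

Examiner: And what arrives?

Candidate: With the level far below the solubility, the bracket of the dissolution rate, solubility minus level, is nearly the solubility. So I keep the large term and treat the small one as a correction. The dissolution coefficient times the solubility is 0.330 mM s⁻¹, the rate into an empty solution, which I call the feed. The level of dissolved substrate is then the feed divided by the draw. The draw is 16 M⁻¹ s⁻¹ times c(partner), plus 32 M⁻¹ s⁻¹ times c(target), plus the correction 0.010 s⁻¹.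

Examiner: Reckon it at the start.

Candidate: There is no target yet, so the draw is 1.61 s⁻¹, and the level is 0.621% of saturation.

Examiner: But the partner decays, and target appears. What then?

Candidate: Decay alone leaves 44.9 mM of partner at 80 s, and without target that gives 1.37% of saturation. The partner used in making target raises this figure, and the draw of the target lowers it. I commit to a level between my two figures. For the target I can say less: the feed delivers at most 52.8% of the charge by then, and I cannot split that by hand.

The forecast gives 26% of target and 1.05% of saturation, on the ground that “the dissolved substrate is consumed far faster than it arrives”.

The flask gives 26.6% of target and 1.05% of saturation. Its readings at 80.0 s, partner 32.0% of its own charge and target 26.6% of the solid substrate charged, make the draw 0.947 s⁻¹, so feed over draw is 1.06% of saturation. The neighbouring flask, charged with 0.800 equiv of partner, holds at 80.0 s partner at 19.7% of its own charge and target at 12.2% of the solid substrate charged. The same feed there meets a draw of 0.332 s⁻¹, which gives a level of 0.994 mM, and that neighbouring flask reads 0.952 mM of dissolved substrate.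

The constants are invented; what happens was integrated by code.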